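## Retrosynthetic overview

1. Target ⇐ C–O bond: site-selective methanolysis of the cis-(3S,4S) 2-aryl-3-benzylsuccinic anhydride at the carbonyl on the benzyl-bearing carbon (ester there, free acid on the aryl-bearing carbon); phenols carried as acetates.
2. cis-Anhydride ⇐ asymmetric syn-hydrogenation of the aryl/benzyl maleic anhydride. The (2S,3S) target belongs to the cis-anhydride (erythro) series, so syn addition of H2 gives the right relative configuration and sets both stereocentres.
3. Maleic anhydride ⇐ Perkin-type condensation of (4-hydroxyphenyl)acetic acid with the (3-hydroxy-4-prenylphenyl)pyruvic acid. This furan-2,5-dione is the only ring that is built; both benzene rings are bought.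
4. Arylpyruvic acid ⇐ hydantoin homologation of 3-hydroxy-4-prenylbenzaldehyde ⇐ Stille prenylation of 4-bromo-3-hydroxybenzaldehyde.

Assumption: for the two chiral catalysts (steps 5 and 6) the enantiomeric series used is the one expected to give the drawn product, by analogy with symmetrical substrates; the sense is confirmed on the first run and the mirror-image catalyst is taken if needed.

## Route

Step 1
Reactants: 1 4-bromo-3-hydroxybenzaldehyde; 2 tributyl(3-methylbut-2-en-1-yl)stannane
Product: 3 3-hydroxy-4-(3-methylbut-2-en-1-yl)benzaldehyde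
Conditions: 2 (1.3 eq), Pd(PPh3)4 (5 mol%), DMF, 90 °C, 12 h
Reagents that add atoms: none
Why: Stille cross-coupling; the aldehyde-activated C–Br bond adds to Pd(0), the allyl group is transferred from tin, and reductive elimination at the less hindered CH2 terminus gives the linear prenyl arene, with the free phenol tolerated.

Step 2
Reactants: 3 3-hydroxy-4-(3-methylbut-2-en-1-yl)benzaldehyde; 4 imidazolidine-2,4-dione (hydantoin)
Product: 5 (5Z)-5-{[3-hydroxy-4-(3-methylbut-2-en-1-yl)phenyl]methylidene}imidazolidine-2,4-dione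
Conditions: 4 (1.2 eq), ethanolamine (1.5 eq), EtOH–H2O, 90 °C, 6 h; then AcOH to pH 5, filter
Reagents that add atoms: none
Why: Knoevenagel-type condensation of the hydantoin C5 methylene with the aldehyde gives the thermodynamic Z-arylidene hydantoin under basic conditions that leave the o-prenylphenol untouched.

Step 3
Reactants: 5 (5Z)-5-{[3-hydroxy-4-(3-methylbut-2-en-1-yl)phenyl]methylidene}imidazolidine-2,4-dione
Product: 6 3-[3-hydroxy-4-(3-methylbut-2-en-1-yl)phenyl]-2-oxopropanoic acid
Conditions: 20% aq. NaOH, reflux under N2, 3 h; then 0 °C, 2 M HCl to pH 2, EtOAc extraction; used at once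
Reagents that add atoms: water, O
Why: Alkaline hydrolysis of an arylidene hydantoin (hydantoin route to arylpyruvic acids) opens the ring and hydrolyses the enamine to the α-keto acid and urea; no hot acid is used, so the o-prenylphenol cannot close to a chroman.

Step 4
Reactants: 6 3-[3-hydroxy-4-(3-methylbut-2-en-1-yl)phenyl]-2-oxopropanoic acid; 7 (4-hydroxyphenyl)acetic acid
Product: 8 4-[4-{[3-acetoxy-4-(3-methylbut-2-en-1-yl)phenyl]methyl}-2,5-dioxo-2,5-dihydrofuran-3-yl]phenyl acetate
Conditions: 7 (1.5 eq), Ac2O (solvent), NaOAc (1 eq), 110 °C, 3 h; aqueous work-up, crystallisation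
Reagents that add atoms: acetic anhydride, CC(=O)OC(C)=O
Why: Perkin-type condensation; the arylacetic acid α-carbon (as its mixed-anhydride enolate) adds to the keto carbonyl, dehydration and ring closure follow, the double bond settles in the tetrasubstituted ring position, and Ac2O acetylates both phenols, giving protection at no extra step.

Step 5
Reactants: 8 4-[4-{[3-acetoxy-4-(3-methylbut-2-en-1-yl)phenyl]methyl}-2,5-dioxo-2,5-dihydrofuran-3-yl]phenyl acetate
Product: 9 4-[(3S,4S)-4-{[3-acetoxy-4-(3-methylbut-2-en-1-yl)phenyl]methyl}-2,5-dioxooxolan-3-yl]phenyl acetate (cis)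
Conditions: [Rh(nbd)2]BF4 (1 mol%), ferrocenyl bisphosphine–thiourea ligand (ZhaoPhos type, 1.1 mol%), H2 (50 bar), CH2Cl2, 40 °C, 24 h; filtered through Celite, used crude
Reagents that add atoms: none
Why: Rh-catalysed asymmetric hydrogenation of a substituted maleic anhydride; syn delivery of H2 fixes the cis relationship and the ligand (thiourea hydrogen-bonded to the anhydride carbonyl) selects the face, so both stereocentres (3S,4S) are set together, while the isolated trisubstituted prenyl alkene and the aryl acetates are inert to cationic Rh–diphosphine catalysts.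

Step 6
Reactants: 9 4-[(3S,4S)-4-{[3-acetoxy-4-(3-methylbut-2-en-1-yl)phenyl]methyl}-2,5-dioxooxolan-3-yl]phenyl acetate
Product: 11 (2S,3S)-2-(4-hydroxyphenyl)-3-{[3-hydroxy-4-(3-methylbut-2-en-1-yl)phenyl]methyl}-4-methoxy-4-oxobutanoic acid (target), via diacetate hemiester 10 (not isolated)
Conditions: (a) quinidine-derived sulfonamide catalyst (9-amino-9-deoxy-epi-quinidine 3,5-bis(trifluoromethyl)benzenesulfonamide, 10 mol%), MeOH (10 eq), MTBE, −20 °C, 24 h; (b) evaporate, 7 M NH3 in MeOH, 0 °C → rt, 2 h; aq. NaH2PO4 (pH 4), EtOAc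
Reagents that add atoms: methanol, CO
Why: Proposed new method: catalyst-controlled site-selective alcoholysis of a non-symmetric, enantioenriched cis-2-aryl-3-benzylsuccinic anhydride with an epimerisable α-aryl centre — the quinuclidine nitrogen acts as general base for MeOH while the sulfonamide N–H binds the anhydride carbonyl, and the catalyst's fixed preference for one carbonyl of a cis-2,3-disubstituted succinic anhydride is matched to the substrate's own bias (C5=O, next to the benzyl-bearing carbon, is less shielded and expels the better α-aryl carboxylate), so the new C–O bond forms at C5, at −20 °C faster than enolisation or ketene formation at C3, and any (3R,4R)-anhydride is diverted to the separable regioisomer, which raises the ee; the closest known reaction type is the cinchona-catalysed desymmetrising methanolysis of meso anhydrides and the parallel kinetic resolution of monosubstituted succinic anhydrides; operation (b) is ordinary ammonolysis of aryl acetates, which leaves the methyl ester and both stereocentres untouched.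

## Compound list

1 | 4-bromo-3-hydroxybenzaldehyde | O=Cc1ccc(Br)c(O)c1 | starting material
2 | tributyl(3-methylbut-2-en-1-yl)stannane | CCCC[Sn](CCCC)(CCCC)CC=C(C)C | starting material
3 | 3-hydroxy-4-(3-methylbut-2-en-1-yl)benzaldehyde | O=Cc1ccc(CC=C(C)C)c(O)c1 | intermediate
4 | imidazolidine-2,4-dione (hydantoin) | O=C1CNC(=O)N1 | starting material
5 | (5Z)-5-{[3-hydroxy-4-(3-methylbut-2-en-1-yl)phenyl]methylidene}imidazolidine-2,4-dione | O=C1NC(=O)/C(=C/c2ccc(CC=C(C)C)c(O)c2)N1 | intermediate
6 | 3-[3-hydroxy-4-(3-methylbut-2-en-1-yl)phenyl]-2-oxopropanoic acid | OC(=O)C(=O)Cc1ccc(CC=C(C)C)c(O)c1 | intermediate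
7 | (4-hydroxyphenyl)acetic acid | OC(=O)Cc1ccc(O)cc1 | starting material
8 | 4-[4-{[3-acetoxy-4-(3-methylbut-2-en-1-yl)phenyl]methyl}-2,5-dioxo-2,5-dihydrofuran-3-yl]phenyl acetate | CC(=O)Oc1ccc(cc1)C1=C(Cc2ccc(CC=C(C)C)c(OC(C)=O)c2)C(=O)OC1=O | intermediate
9 | 4-[(3S,4S)-4-{[3-acetoxy-4-(3-methylbut-2-en-1-yl)phenyl]methyl}-2,5-dioxooxolan-3-yl]phenyl acetate (cis) | O=C1[C@@H](Cc2ccc(CC=C(C)C)c(OC(C)=O)c2)[C@H](C(=O)O1)c3ccc(OC(C)=O)cc3 | intermediate
10 | (2S,3S)-2-(4-acetoxyphenyl)-3-{[3-acetoxy-4-(3-methylbut-2-en-1-yl)phenyl]methyl}-4-methoxy-4-oxobutanoic acid | COC(=O)[C@@H](Cc1ccc(CC=C(C)C)c(OC(C)=O)c1)[C@H](C(=O)O)c1ccc(OC(C)=O)cc1 | intermediate (not isolated)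
11 | (2S,3S)-2-(4-hydroxyphenyl)-3-{[3-hydroxy-4-(3-methylbut-2-en-1-yl)phenyl]methyl}-4-methoxy-4-oxobutanoic acid | COC(=O)[C@@H](Cc1ccc(CC=C(C)C)c(O)c1)[C@H](C(=O)O)c1ccc(O)cc1 | target

## Step count and risks

Total step count: 6. Longest linear sequence: 6 (1 → 3 → 5 → 6 → 8 → 9 → 11).

The three steps most likely to fail:

**Step 6 (proposed new step).** The risks are an insufficient site ratio, epimerisation of C3 to the trans anhydride, and a base-induced ketene pathway that would put the ester on the aryl side. The fallback gives up catalyst control and uses known chemistry. It sets out from 9: stirring in neat MeOH without any catalyst at 0 °C → rt (neutral, substrate-controlled alcoholysis, with no base that could enolise C3) gives 10 together with its regioisomer (2S,3S)-2-{[3-acetoxy-4-(3-methylbut-2-en-1-yl)phenyl]methyl}-3-(4-acetoxyphenyl)-4-methoxy-4-oxobutanoic acid F8. The two constitutional isomers are separated on silica (AcOH-doped eluent) or by preparative HPLC. The fallback comes back to the route at 10, which is deacetylated with NH3/MeOH as in operation (b) to give 11. The expected ratio is only modest (perhaps 2–4:1), so the cost is yield.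

**Step 5.** The tetrasubstituted, unsymmetrical aryl/benzyl maleic anhydride is at the demanding end of what this catalyst class has been shown to hydrogenate; conversion or ee may be poor. The fallback replaces asymmetric hydrogenation by resolution. It sets out from 8: hydrogenation with achiral [Rh(cod)(dppb)]BF4 (H2 50 bar, CH2Cl2) gives the racemic cis-anhydride, that is 9 mixed 1:1 with its enantiomer 4-[(3R,4R)-4-{[3-acetoxy-4-(3-methylbut-2-en-1-yl)phenyl]methyl}-2,5-dioxooxolan-3-yl]phenyl acetate F5, and so comes back to the route at 9. Step 6 is then run unchanged and acts as a parallel kinetic resolution: 9 goes on to 10 and 11, while F5 is opened at the other carbonyl to (2R,3R)-2-{[3-acetoxy-4-(3-methylbut-2-en-1-yl)phenyl]methyl}-3-(4-acetoxyphenyl)-4-methoxy-4-oxobutanoic acid F6. The ammonia treatment turns F6 into (2R,3R)-2-{[3-hydroxy-4-(3-methylbut-2-en-1-yl)phenyl]methyl}-3-(4-hydroxyphenyl)-4-methoxy-4-oxobutanoic acid F7, a constitutional isomer of 11 that is removed by ordinary chromatography. A final chiral SFC polish removes any residual enantiomer. Maximum yield is 50%.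

**Step 4.** The arylpyruvic acid can form its enol acetate or self-condense in hot Ac2O, so the cross-condensation may be low-yielding. The fallback builds the same anhydride by a Wittig olefination instead of a Perkin condensation. It sets out from 3 (bypassing 5 and 6) and 7.
- 3 is acetylated (Ac2O, pyridine) to 3-acetoxy-4-(3-methylbut-2-en-1-yl)benzaldehyde F1.
- 7 is condensed with glyoxylic acid monohydrate in Ac2O/Et3N to 4-(2,5-dioxo-2,5-dihydrofuran-3-yl)phenyl acetate F2.
- F2 takes up PPh3 (THF, rt) at its unsubstituted ring carbon to give, after proton shift, the ylide 4-[2,5-dioxo-4-(triphenyl-λ5-phosphanylidene)oxolan-3-yl]phenyl acetate F3 (racemic, not isolated).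
- F3 and F1 undergo Wittig reaction (THF, reflux) to 4-[(4E)-4-{[3-acetoxy-4-(3-methylbut-2-en-1-yl)phenyl]methylidene}-2,5-dioxooxolan-3-yl]phenyl acetate F4 (racemic).
- Et3N (CH2Cl2, rt) moves the exocyclic double bond of F4 into the ring, and the fallback comes back to the route at 8.

## Further compounds

F1 | step 4 | 3-acetoxy-4-(3-methylbut-2-en-1-yl)benzaldehyde | CC(=O)Oc1cc(C=O)ccc1CC=C(C)C
F2 | step 4 | 4-(2,5-dioxo-2,5-dihydrofuran-3-yl)phenyl acetate | CC(=O)Oc1ccc(cc1)C1=CC(=O)OC1=O
F3 | step 4 | 4-[2,5-dioxo-4-(triphenyl-λ5-phosphanylidene)oxolan-3-yl]phenyl acetate (racemic) | CC(=O)Oc1ccc(cc1)C2C(=O)OC(=O)C2=P(c3ccccc3)(c4ccccc4)c5ccccc5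
F4 | step 4 | 4-[(4E)-4-{[3-acetoxy-4-(3-methylbut-2-en-1-yl)phenyl]methylidene}-2,5-dioxooxolan-3-yl]phenyl acetate (racemic) | CC(=O)Oc1ccc(cc1)C2C(=O)OC(=O)/C2=C/c3ccc(CC=C(C)C)c(OC(C)=O)c3
F5 | step 5 | 4-[(3R,4R)-4-{[3-acetoxy-4-(3-methylbut-2-en-1-yl)phenyl]methyl}-2,5-dioxooxolan-3-yl]phenyl acetate | O=C1[C@H](Cc2ccc(CC=C(C)C)c(OC(C)=O)c2)[C@@H](C(=O)O1)c3ccc(OC(C)=O)cc3
F6 | step 5 | (2R,3R)-2-{[3-acetoxy-4-(3-methylbut-2-en-1-yl)phenyl]methyl}-3-(4-acetoxyphenyl)-4-methoxy-4-oxobutanoic acid | OC(=O)[C@H](Cc1ccc(CC=C(C)C)c(OC(C)=O)c1)[C@@H](C(=O)OC)c1ccc(OC(C)=O)cc1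
F7 | step 5 | (2R,3R)-2-{[3-hydroxy-4-(3-methylbut-2-en-1-yl)phenyl]methyl}-3-(4-hydroxyphenyl)-4-methoxy-4-oxobutanoic acid | OC(=O)[C@H](Cc1ccc(CC=C(C)C)c(O)c1)[C@@H](C(=O)OC)c1ccc(O)cc1
F8 | step 6 | (2S,3S)-2-{[3-acetoxy-4-(3-methylbut-2-en-1-yl)phenyl]methyl}-3-(4-acetoxyphenyl)-4-methoxy-4-oxobutanoic acid | OC(=O)[C@@H](Cc1ccc(CC=C(C)C)c(OC(C)=O)c1)[C@H](C(=O)OC)c1ccc(OC(C)=O)cc1
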